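Whatever the order of addition, each flask receives the same charge, 0.11 M of starting complex and 0.121 M of incoming ligand, so the recipes differ in what meets what, and when.

| setting | noon | summer | dusk | spring |
|---|---|---|---|---|
| starting complex | 0.11 M | 0.11 M | 0.11 M (fed, over 1.5 min) | 0.11 M |
| incoming ligand | 0.121 M (fed, over 1.5 min) | 0.121 M | 0.121 M | 0.121 M (in portions, 3, over 1.5 min) |
| time | 2.5 min | 2.5 min | 2.5 min | 2.5 min |
| remark | all else is in the flask from the start; the feed brings no volume worth counting | everything together at the start | all else is in the flask from the start; the feed brings no volume worth counting | first portion at the start, last at 1.5 min |

    complex with one exchanged → side product (k1 = 0.126 s⁻¹)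
    complex with one exchanged + incoming ligand ⇌ leaving ligand + complex with two exchanged (K2 = 9.04, k2 = 5.54 M⁻¹ s⁻¹)
    2 starting complex → self-condensation product (k3 = 0.756 M⁻¹ s⁻¹)
    starting complex + incoming ligand ⇌ leaving ligand + complex with one exchanged (K4 = 0.10, k4 = 0.750 M⁻¹ s⁻¹)
    crystals ⇌ leaving ligand, rate k5*(cs5 - [leaving ligand]) while solid is left; crystals form when [leaving ligand] > cs5 (cs5 = 3.1 mM, k5 = 4.79 s⁻¹)
    complex with two exchanged + incoming ligand ⇌ leaving ligand + complex with three exchanged (K6 = 1.9, k6 = 0.898 M⁻¹ s⁻¹)

- a species is counted by the starting complex in it: one self-condensation product counts as two
- amounts and yields of leaving ligand count crystals too
- for a step with 2 of a species take k times the square, and two of it per event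
- given per volume of solution although it is solid: crystals
- run time (noon): 2.5 min

- the best flask by share of complex with three exchanged in complex with three exchanged plus side product; "all alike" if 1.5 percentage points covers them all (noon / summer / dusk / spring / all alike)
- share of complex with three exchanged in complex with three exchanged plus side product at the end, noon
- share of complex with three exchanged in complex with three exchanged plus side product at the end, summer
- share of complex with three exchanged in complex with three exchanged plus side product at the end, dusk
- share of complex with three exchanged in complex with three exchanged plus side product at the end, spring

I count in powers of ten below the run of 150 s. The top rung is the crystals: with solid present, dissolved leaving ligand relaxes towards its solubility with a half-life of 0.145 s, shorter than the next rung and 3.01 powers below the run, so once crystals exist I take dissolved leaving ligand to sit near its solubility of 3.1 mM. Next comes complex with one exchanged, which passes onward with a forward half-life of 1.0 s at charged ligand, 2.18 powers down. Then comes a cluster: complex with one exchanged goes to side product with a half-life of 5.50 s, starting complex has a first half-life of 6.01 s by self-condensation, and its forward half-life by the first exchange at charged ligand is 7.64 s, about 1.40 powers down.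

Because the forward half-life of complex with one exchanged is shorter than that of starting complex by the first exchange, I take complex with one exchanged as a short-lived intermediate, and its fate as a race at each moment. I carry the even-split level: the free incoming ligand at which complex with one exchanged goes equally to side product and onward by the forward step, which is the side-product rate constant over the forward constant of the second exchange, 0.0227 M. Free ligand over this level is the selectivity factor of that branch.

In summer the charge stands at 5.33 times the level, so at the start 84.2% goes onward by the forward step, and that share falls as ligand is used. In noon the feed needs 16.9 s to reach the level even if nothing consumed ligand, and for that moment I reckon, from self-condensation by itself, about a quarter of the starting complex. In spring the first portion stands at 1.77 times the level, below summer's start. So I commit to summer as best, with noon and spring under it; dusk I cannot place by hand.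

The forecast names noon as best, with noon 67%, summer 60%, dusk 59% and spring 65%, on the ground that feeding “leaves ligand in excess late on, favouring the three-exchanged complex”. I differ from it on the top flask.

The simulation gives summer as best: noon 56.9%, summer 64.9%, dusk 58.1%, spring 51.7%. The forecast's spring number is what everything added at the start gives.

In summer at 0.131 min, complex with one exchanged goes onward by the forward step 2.8 times as fast as to side product, which on the even-split level means free incoming ligand near 0.0642 M, above the level. A neighbour of summer charged with 0.030 M of incoming ligand starts at 1.32 times the level, ends at 0.00439 M, below it, and gives a share of 21.4%.

The constants used here were set for the occasion, and the outcome is calculated.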